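A factor of 2.96 separates the oak run at 10 °C from the alder run at −5 °C, and the two new flasks are read from that factor.

in all of them: gas phase 6.9 mM (held)
- alder: substrate 48 mM; temperature −5 °C; run made earlier
- oak: substrate 75 mM; temperature 10 °C; run made earlier
- Friday's: substrate 34 mM; temperature 0 °C; time 6.0 min
- Sunday's: substrate 34 mM; temperature 20 °C; time 6.0 min

- alder (time / min: target / %): 1.00: 0; 2.00: 7; 3.00: 9; 4.00: 9; 5.00: 9; 6.00: 10; 8.00: 15
- oak (time / min: target / %): 0.667: 6; 1.33: 7; 2.00: 9; 2.50: 13; 3.00: 17; 4.00: 21; 5.00: 26

(each reading ± 2 percentage points)

- at the start none of the gas phase is in solution

1. which of the two there is more of at the end, Friday's (target / isomer of the product)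
2. which of the two there is more of at the end, Sunday's (target / isomer of the product)
3. amount of target at the end, in percent of the substrate charged, Friday's
4. amount of target at the end, in percent of the substrate charged, Sunday's

Let k be the apparent first-order constant of substrate going to target (pseudo-first-order, with the gas phase held): minus the logarithm of the fraction of the charge not read as target, divided by the time. The conversion is assumed not to depend on the charge. The last readings give 0.0203 /min for the alder run and 0.0602 /min for the oak run. With a constant factor per degree, k at 6.0 min gives 16.1% target for Friday's and 52.6% for Sunday's.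

The weak link is the last alder reading, which jumps from 10% to 15% in a single step with a scatter of 2 percentage points. So each run's constant is reforged as the mean over its last two readings: 0.0189 /min for alder and 0.0596 /min for oak. Their ratio is the temperature factor F, 3.15, taken over the span between the two runs. Friday's then has k = 0.0277 /min and Sunday's k = 0.128 /min. The committed figures are 15.3% for Friday's and 53.6% for Sunday's. Target is called ahead of the isomer of the product in both flasks, a judgement, since the runs read no isomer.

The forecast says 14% with target ahead for Friday's and 35% with isomer of the product ahead for Sunday's, lower than the 53.6% here, a figure it reaches after a discount for “any lag, diversion to the isomer, or further loss”.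

Friday's gives 15.0% target against 3.14% isomer of the product, and Sunday's gives 55.9% against 3.48%.

    gas phase ⇌ dissolved gas, rate k1*(csat - [dissolved gas]) (kL = 0.0964 /s)
    substrate + dissolved gas → target (k = 0.120 /M/s, Ea = 53.0 kJ/mol)
    2 dissolved gas → self-condensation product (k = 0.610 /M/s, Ea = 53.0 kJ/mol)
    target ⇌ isomer of the product (K = 0.280, k = 0.00247 /s, Ea = 89.0 kJ/mol, ΔH = −50.0 kJ/mol)
    substrate ⇌ dormant form (K = 0.600, k = 0.00218 /s, Ea = 83.0 kJ/mol, ΔH = −54.0 kJ/mol)
    (constants at 0 °C)

In Friday's at 2.21 min, the half-life of substrate by the forward step into the dormant form alone is 5.3 min, shorter than the 25.0 min that Friday's k gives for conversion to target. At 6.00 min the dormant form holds 28.7% of the charge in Friday's and 4.34% in Sunday's. Carried to a repeat of Friday's at −25 °C, F gives 2.43% target, and that flask holds 2.64%.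

The earlier runs and the new flask were generated by integration with constants of no real substance; scatter was added.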